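**Retrosynthetic overview**

1. Target ⇐ desilylation and O6 acylation of a 6-hydroxy-12,8-olide ⇐ lactone walk (O6 → O8 translactonisation) from the isomeric 8-hydroxy-12,6-olide.
2. Key disconnection C7–C8: intramolecular CrCl2-mediated allylation of a C8 aldehyde by an α-(bromomethyl)butenolide; it closes the ten-membered carbocycle, sets C7 and C8 and creates the C11=C13 methylene group.
3. Enabling feature: C7 is the γ-carbon of the C13–C11(=C7)–C12 carboxyallyl unit and lies between two oxygen-bearing carbons, C6 and C8, both γ to C12. C12 can therefore be parked on O6 as a temporary butenolide ring (O6, C6, C7, C11, C12), absent from the target, which fixes the allyl geometry and the C7 face while C8 is the electrophile; the lactone later moves to O8.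
4. Linear precursor: C6 by CBS reduction of an ynone, then hydroalumination/iodination and carbonylative lactonisation; Z-C4=C5 and C2 from a catalytic asymmetric vinylogous aldol that closes a temporary dihydropyranone; Z-C1=C10 by anti-carbomagnesiation of (R)-but-3-yne-1,2-diol (C9 from methyl (S)-glycerate acetonide).
5. Order of ring formation: dihydropyranone (step 7, opened in step 8), butenolide (step 13), ten-membered carbocycle (step 17), γ-lactone on O8 (step 18).

Key step: step 17

Remark: germacrane numbering (C1–C15, O2, O6, O8, O9) is used for all intermediates; the sense of induction in steps 7 and 11 is assigned from the accepted models for these catalyst types.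

**Route**

Step 1
Reactants: 1 methyl (S)-2,2-dimethyl-1,3-dioxolane-4-carboxylate
Product: 3 (R)-4-ethynyl-2,2-dimethyl-1,3-dioxolane, via aldehyde 2 (not isolated)
Conditions: i-Bu2AlH (1.1 equiv), CH2Cl2, −78 °C; then MeOH, dimethyl (1-diazo-2-oxopropyl)phosphonate, K2CO3, −78 °C to rt
Reagents that add atoms: dimethyl (1-diazo-2-oxopropyl)phosphonate, CC(=O)C(=[N+]=[N-])P(=O)(OC)OC
Why: Half-reduction of the ester by i-Bu2AlH at −78 °C stops at the aluminium hemiacetal, and the aldehyde released by methanol is homologated in the same flask by the Seyferth–Gilbert reaction in its Ohira–Bestmann form, which leaves an α-alkoxy stereocentre untouched, so the centre of 1 is carried over and becomes C9.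

Step 2
Reactants: 3 (R)-4-ethynyl-2,2-dimethyl-1,3-dioxolane
Product: 4 (R)-but-3-yne-1,2-diol
Conditions: p-TsOH·H2O (cat.), MeOH, rt; solid NaHCO3, filter, concentrate
Reagents that add atoms: none
Why: Acid-catalysed transacetalisation to methanol (acetal cleavage) removes the acetonide and frees the propargylic hydroxyl group that the next step needs as a directing group, without touching the alkyne or C9.

Step 3
Reactants: 4 (R)-but-3-yne-1,2-diol
Product: 6 (2R,3Z)-4-iodo-3-methylbut-3-ene-1,2-diol, via alkenylmagnesium 5 (not isolated)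
Conditions: MeMgBr (4.5 equiv), CuI (0.2 equiv), Et2O/THF, −20 °C to rt; then I2, −78 to 0 °C
Reagents that add atoms: methylmagnesium bromide, C[Mg]Br; iodine, II
Why: Copper-catalysed anti-carbomagnesiation of a propargylic alkoxide puts the methyl group on the internal alkyne carbon and magnesium on the terminal carbon, held cis to the carbinol carbon in a five-membered magnesium alkoxide chelate, and iodinolysis with retention gives the Z-iodoalkene that fixes the C1=C10 geometry.

Step 4
Reactants: 6 (2R,3Z)-4-iodo-3-methylbut-3-ene-1,2-diol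
Product: 7 (2R,3Z)-1,2-bis(tert-butyldimethylsilyloxy)-4-iodo-3-methylbut-3-ene
Conditions: t-BuMe2SiCl (2.5 equiv), imidazole, DMF, rt
Reagents that add atoms: tert-butyldimethylsilyl chloride, CC(C)(C)[Si](C)(C)Cl
Why: Standard imidazole-promoted silylation protects both hydroxyl groups, the primary O8 ether being removable later beside the hindered secondary ones.

Step 5
Reactants: 7 (2R,3Z)-1,2-bis(tert-butyldimethylsilyloxy)-4-iodo-3-methylbut-3-ene
Product: 9 (2Z,4R)-4,5-bis(tert-butyldimethylsilyloxy)-3-methylpent-2-enal, via alkenyllithium 8 (not isolated)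
Conditions: t-BuLi (2.1 equiv), Et2O, −78 °C; then DMF, −78 to 0 °C
Reagents that add atoms: N,N-dimethylformamide, CN(C)C=O
Why: Iodine–lithium exchange with two equivalents of t-BuLi at −78 °C in ether proceeds with retention of alkene geometry, and the alkenyllithium is trapped by DMF (Bouveault formylation) before a 1,4 O-to-C silyl shift can compete, giving the Z-enal.

Step 6
Reactants: 10 ethyl 3-methylbut-2-enoate
Product: 12 1-ethoxy-3-methyl-1-(trimethylsilyloxy)buta-1,3-diene, via lithium dienolate 11 (not isolated)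
Conditions: i-Pr2NH, n-BuLi, THF, −78 °C; 10; then Me3SiCl, −78 °C to rt
Reagents that add atoms: chlorotrimethylsilane, C[Si](C)(C)Cl
Why: Kinetic γ-deprotonation of the β,β-dimethylacrylate and O-silylation of the lithium dienolate (silyl ketene acetal formation) give the vinylogous nucleophile.

Step 7
Reactants: 9 (2Z,4R)-4,5-bis(tert-butyldimethylsilyloxy)-3-methylpent-2-enal; 12 1-ethoxy-3-methyl-1-(trimethylsilyloxy)buta-1,3-diene
Product: 14 (6S)-6-[(1Z,3R)-3,4-bis(tert-butyldimethylsilyloxy)-2-methylbut-1-enyl]-4-methyl-5,6-dihydro-2H-pyran-2-one, via aldolate 13 (not isolated)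
Conditions: Cu(OTf)2 (10 mol %), (S)-Tol-BINAP (11 mol %), Bu4N[Ph3SiF2] (20 mol %), THF, −40 °C to rt
Reagents that add atoms: none
Why: Catalytic asymmetric vinylogous Mukaiyama aldol reaction through a chiral copper dienolate: γ-attack on the aldehyde sets C2 under ligand control ((S)-Tol-BINAP chosen by analogy with the accepted sense of induction for lactone-forming aldols of crotonate dienolates, the remote C9 centre having little influence), and the aldolate closes on the ester through the Z-enoate, so that the temporary six-membered lactone fixes the C4=C5 double bond as Z.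

Step 8
Reactants: 14 (6S)-6-[(1Z,3R)-3,4-bis(tert-butyldimethylsilyloxy)-2-methylbut-1-enyl]-4-methyl-5,6-dihydro-2H-pyran-2-one
Product: 15 (2Z,5S,6Z,8R)-8,9-bis(tert-butyldimethylsilyloxy)-5-hydroxy-N-methoxy-N,3,7-trimethylnona-2,6-dienamide
Conditions: MeNH(OMe)·HCl, AlMe3, CH2Cl2, 0 °C to rt
Reagents that add atoms: N,O-dimethylhydroxylamine hydrochloride, CNOC.Cl
Why: Aminolysis of the lactone by the aluminium amide of N,O-dimethylhydroxylamine (Weinreb amide formation) opens the temporary ring under non-basic conditions that keep the Z-enoate geometry, and frees O2.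

Step 9
Reactants: 15 (2Z,5S,6Z,8R)-8,9-bis(tert-butyldimethylsilyloxy)-5-hydroxy-N-methoxy-N,3,7-trimethylnona-2,6-dienamide
Product: 16 (2Z,5S,6Z,8R)-5,8,9-tris(tert-butyldimethylsilyloxy)-N-methoxy-N,3,7-trimethylnona-2,6-dienamide
Conditions: t-BuMe2SiOTf, 2,6-lutidine, CH2Cl2, −78 °C
Reagents that add atoms: tert-butyldimethylsilyl trifluoromethanesulfonate, CC(C)(C)[Si](C)(C)OS(=O)(=O)C(F)(F)F
Why: Silylation with the silyl triflate and 2,6-lutidine at low temperature is faster than relactonisation of the Z-δ-hydroxy amide and protects O2.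

Step 10
Reactants: 16 (2Z,5S,6Z,8R)-5,8,9-tris(tert-butyldimethylsilyloxy)-N-methoxy-N,3,7-trimethylnona-2,6-dienamide; 17 tert-butyldimethyl(prop-2-ynyloxy)silane
Product: 19 (5Z,8S,9Z,11R)-1,8,11,12-tetrakis(tert-butyldimethylsilyloxy)-6,10-dimethyldodeca-5,9-dien-2-yn-4-one, via lithium acetylide 18 (not isolated)
Conditions: 17, n-BuLi, THF, −78 °C; then 16, −78 to −20 °C; aq. NH4Cl
Reagents that add atoms: none
Why: Acylation of a lithium acetylide by a Weinreb amide stops at the ketone because the chelated tetrahedral intermediate survives until work-up, and brings in C7, C11 and C13.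

Step 11
Reactants: 19 (5Z,8S,9Z,11R)-1,8,11,12-tetrakis(tert-butyldimethylsilyloxy)-6,10-dimethyldodeca-5,9-dien-2-yn-4-one
Product: 20 (4R,5Z,8S,9Z,11R)-1,8,11,12-tetrakis(tert-butyldimethylsilyloxy)-6,10-dimethyldodeca-5,9-dien-2-yn-4-ol
Conditions: (R)-2-methyl-CBS-oxazaborolidine (0.5 equiv), catecholborane, toluene, −78 °C
Reagents that add atoms: none
Why: Corey–Bakshi–Shibata reduction, in which the alkynyl group acts as the small and the β,β-disubstituted Z-alkenyl group as the large substituent, so that the (R)-oxazaborolidine delivers hydride to the ketone face that gives the 6R carbinol under reagent control.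

Step 12
Reactants: 20 (4R,5Z,8S,9Z,11R)-1,8,11,12-tetrakis(tert-butyldimethylsilyloxy)-6,10-dimethyldodeca-5,9-dien-2-yn-4-ol
Product: 22 (2Z,4R,5Z,8S,9Z,11R)-1,8,11,12-tetrakis(tert-butyldimethylsilyloxy)-2-iodo-6,10-dimethyldodeca-2,5,9-trien-4-ol, via alkenylalanate 21 (not isolated)
Conditions: NaAlH2(OCH2CH2OMe)2 (Red-Al, 1.5 equiv), THF, 0 °C to rt; then I2 in THF, −78 to 0 °C
Reagents that add atoms: iodine, II
Why: Hydroxyl-directed trans-hydroalumination of the propargylic alcohol places hydride on C7 and aluminium on C11 within a five-membered alkoxyaluminate, and iodinolysis with retention gives the Z-iodoalkene with iodine cis to the C6 carbinol, the silylated O13 not competing as a directing group.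

Step 13
Reactants: 22 (2Z,4R,5Z,8S,9Z,11R)-1,8,11,12-tetrakis(tert-butyldimethylsilyloxy)-2-iodo-6,10-dimethyldodeca-2,5,9-trien-4-ol
Product: 23 (5R)-3-(tert-butyldimethylsilyloxymethyl)-5-[(1Z,4S,5Z,7R)-4,7,8-tris(tert-butyldimethylsilyloxy)-2,6-dimethylocta-1,5-dienyl]furan-2(5H)-one
Conditions: PdCl2(PPh3)2 (5 mol %), CO (1 atm), K2CO3, THF, 40 °C
Reagents that add atoms: carbon monoxide, [C-]#[O+]
Why: Palladium-catalysed carbonylative lactonisation of a Z-γ-iodoallylic alcohol: oxidative addition to zerovalent palladium, CO insertion and capture of the acylpalladium species by the cis hydroxyl group close the butenolide, the temporary ring that holds C6 cis to C12.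

Step 14
Reactants: 23 (5R)-3-(tert-butyldimethylsilyloxymethyl)-5-[(1Z,4S,5Z,7R)-4,7,8-tris(tert-butyldimethylsilyloxy)-2,6-dimethylocta-1,5-dienyl]furan-2(5H)-one
Product: 24 (5R)-5-[(1Z,4S,5Z,7R)-4,7-bis(tert-butyldimethylsilyloxy)-8-hydroxy-2,6-dimethylocta-1,5-dienyl]-3-(hydroxymethyl)furan-2(5H)-one
Conditions: HF·pyridine, pyridine, THF, 0 °C
Reagents that add atoms: none
Why: Buffered HF·pyridine cleaves primary tert-butyldimethylsilyl ethers much faster than hindered secondary ones (selective desilylation), so O8 and O13 are freed without base that could isomerise the butenolide.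

Step 15
Reactants: 24 (5R)-5-[(1Z,4S,5Z,7R)-4,7-bis(tert-butyldimethylsilyloxy)-8-hydroxy-2,6-dimethylocta-1,5-dienyl]-3-(hydroxymethyl)furan-2(5H)-one
Product: 25 (5R)-3-(bromomethyl)-5-[(1Z,4S,5Z,7R)-4,7-bis(tert-butyldimethylsilyloxy)-8-hydroxy-2,6-dimethylocta-1,5-dienyl]furan-2(5H)-one
Conditions: N-bromosuccinimide (2.5 equiv), Me2S (3 equiv), CH2Cl2, −30 to 0 °C; aqueous work-up
Reagents that add atoms: N-bromosuccinimide, O=C1CCC(=O)N1Br
Why: Corey–Kim halogenation: both alcohols form alkoxysulfonium salts but only the allylic one at C13 is displaced by bromide at 0 °C, the saturated one at C8 returning as the alcohol on aqueous work-up.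

Step 16
Reactants: 25 (5R)-3-(bromomethyl)-5-[(1Z,4S,5Z,7R)-4,7-bis(tert-butyldimethylsilyloxy)-8-hydroxy-2,6-dimethylocta-1,5-dienyl]furan-2(5H)-one
Product: 26 (2R,3Z,5S,7Z)-8-[(2R)-4-(bromomethyl)-5-oxo-2,5-dihydrofuran-2-yl]-2,5-bis(tert-butyldimethylsilyloxy)-3,7-dimethylocta-3,7-dienal
Conditions: Dess–Martin periodinane, NaHCO3, CH2Cl2, 0 °C to rt
Reagents that add atoms: none
Why: Dess–Martin oxidation under buffered, non-basic conditions gives the α-silyloxy aldehyde without epimerising C9 and without touching the allylic bromide or the butenolide.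

Step 17
Reactants: 26 (2R,3Z,5S,7Z)-8-[(2R)-4-(bromomethyl)-5-oxo-2,5-dihydrofuran-2-yl]-2,5-bis(tert-butyldimethylsilyloxy)-3,7-dimethylocta-3,7-dienal
Product: 28 (1(10)Z,4Z,2S,6R,7R,8R,9R)-2,9-bis(tert-butyldimethylsilyloxy)-8-hydroxygermacra-1(10),4,11(13)-trien-12,6-olide, via allylchromium 27 (not isolated)
Conditions: CrCl2 (8 equiv), THF, 4 Å molecular sieves, rt; 26 added by syringe pump over 12 h (final 0.003 M); aqueous work-up
Reagents that add atoms: none
Why: Two equivalents of CrCl2 reduce the allylic C13–Br bond (divalent to trivalent chromium) to an allylchromium reagent that adds through its γ-carbon C7 to the C8 aldehyde in a six-membered Zimmerman–Traxler chair with allylic transposition, which also creates the C11=C13 exocyclic methylene group. This is a Nozaki–Hiyama–Kishi allylation, closest to the known CrCl2-mediated additions of 3-(bromomethyl)furan-2(5H)-one to aldehydes and to chromium-mediated macrocyclisations of ω-formyl allylic bromides. One ring is closed, the ten-membered carbocycle, in the 10-exo-trig mode (the C=O bond stays outside the new ring), at high dilution and helped by the two Z-trisubstituted alkenes that pre-bend the chain. C7 is controlled by C6 through the temporary butenolide ring, the aldehyde adding to the ring face anti to the C5 substituent (6,7-trans); C8 is controlled by the chair, because the ring locks C6 cis to C12 (E-type allylmetal) and the C9 branch sits pseudo-equatorial, which gives the 7,8-anti and hence 8R, 8,9-syn arrangement of the target. The selectivities needed are γ- over α-attack (inherent to the cyclic transition state), intra- over intermolecular coupling (dilution), aldehyde over lactone (trivalent allylchromium reagents do not add to esters) and dominance of the butenolide-controlled chair over the polar Felkin–Anh bias of the C9 silyloxy group, which both competing chairs can accommodate with the C9–O bond anti to the forming bond.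

Step 18
Reactants: 28 (1(10)Z,4Z,2S,6R,7R,8R,9R)-2,9-bis(tert-butyldimethylsilyloxy)-8-hydroxygermacra-1(10),4,11(13)-trien-12,6-olide
Product: 29 (1(10)Z,4Z,2S,6R,7S,8R,9R)-2,9-bis(tert-butyldimethylsilyloxy)-6-hydroxygermacra-1(10),4,11(13)-trien-12,8-olide
Conditions: DBU (0.2 equiv), CH2Cl2, 0 °C to rt; chromatography, recovered 28 resubmitted
Reagents that add atoms: none
Why: Base-catalysed translactonisation, a 1,3 O-to-O acyl shift through a bicyclic tetrahedral intermediate, moves the C12 acyl group from O6 to the neighbouring O8 (both oxygens are cis to H7, so either lactone is trans-fused), which trades the temporary ring for the lactone of the target without touching a stereocentre; the two hydroxy lactones equilibrate, 29 is separated and recovered 28 is resubmitted.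

Step 19
Reactants: 29 (1(10)Z,4Z,2S,6R,7S,8R,9R)-2,9-bis(tert-butyldimethylsilyloxy)-6-hydroxygermacra-1(10),4,11(13)-trien-12,8-olide; 30 (R)-2-methylbutanoic acid
Product: 31 (1(10)Z,4Z,2S,6R,7S,8R,9R)-2,9-bis(tert-butyldimethylsilyloxy)-6-[(R)-2-methylbutanoyloxy]germacra-1(10),4,11(13)-trien-12,8-olide
Conditions: N,N'-dicyclohexylcarbodiimide, DMAP (cat.), CH2Cl2, 0 °C to rt
Reagents that add atoms: none
Why: Steglich esterification of the allylic O6 hydroxyl group, the only free hydroxyl group of 29, with the R acid, whose α-stereocentre is not epimerised by carbodiimide activation with catalytic DMAP at low temperature.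

Step 20
Reactants: 31 (1(10)Z,4Z,2S,6R,7S,8R,9R)-2,9-bis(tert-butyldimethylsilyloxy)-6-[(R)-2-methylbutanoyloxy]germacra-1(10),4,11(13)-trien-12,8-olide
Product: 32 (1(10)Z,4Z,2S,6R,7S,8R,9R)-2,9-dihydroxy-6-[(R)-2-methylbutanoyloxy]germacra-1(10),4,11(13)-trien-12,8-olide
Conditions: HF·pyridine, pyridine, THF, 0 °C to rt
Reagents that add atoms: none
Why: Fluoride cleavage of the two secondary silyl ethers (desilylation) under mildly acidic buffered conditions leaves the α-methylene lactone, the allylic ester and both Z-alkenes untouched and gives the target.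

**Compound list**

1 | methyl (S)-2,2-dimethyl-1,3-dioxolane-4-carboxylate | COC(=O)[C@@H]1COC(C)(C)O1 | starting material
2 | (S)-2,2-dimethyl-1,3-dioxolane-4-carbaldehyde | O=C[C@@H]1COC(C)(C)O1 | intermediate
3 | (R)-4-ethynyl-2,2-dimethyl-1,3-dioxolane | C#C[C@@H]1COC(C)(C)O1 | intermediate
4 | (R)-but-3-yne-1,2-diol | C#C[C@@H](O)CO | intermediate
5 | (Z)-alkenylmagnesium bromide from 4, as its bis(bromomagnesium) alkoxide | Br[Mg]/C=C(/C)[C@@H](O[Mg]Br)CO[Mg]Br | intermediate
6 | (2R,3Z)-4-iodo-3-methylbut-3-ene-1,2-diol | I/C=C(/C)[C@@H](O)CO | intermediate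
7 | (2R,3Z)-1,2-bis(tert-butyldimethylsilyloxy)-4-iodo-3-methylbut-3-ene | I/C=C(/C)[C@@H](O[Si](C)(C)C(C)(C)C)CO[Si](C)(C)C(C)(C)C | intermediate
8 | (Z)-alkenyllithium from 7 | [Li]/C=C(/C)[C@@H](O[Si](C)(C)C(C)(C)C)CO[Si](C)(C)C(C)(C)C | intermediate
9 | (2Z,4R)-4,5-bis(tert-butyldimethylsilyloxy)-3-methylpent-2-enal | O=C/C=C(/C)[C@@H](O[Si](C)(C)C(C)(C)C)CO[Si](C)(C)C(C)(C)C | intermediate
10 | ethyl 3-methylbut-2-enoate | CCOC(=O)C=C(C)C | starting material
11 | lithium dienolate of 10 | CCOC(O[Li])=CC(C)=C | intermediate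
12 | 1-ethoxy-3-methyl-1-(trimethylsilyloxy)buta-1,3-diene | CCOC(O[Si](C)(C)C)=CC(C)=C | intermediate
13 | ethyl (2Z,5S,6Z,8R)-8,9-bis(tert-butyldimethylsilyloxy)-5-hydroxy-3,7-dimethylnona-2,6-dienoate, present as its copper or silyl aldolate | CCOC(=O)/C=C(C)\C[C@H](O)/C=C(/C)[C@@H](O[Si](C)(C)C(C)(C)C)CO[Si](C)(C)C(C)(C)C | intermediate
14 | (6S)-6-[(1Z,3R)-3,4-bis(tert-butyldimethylsilyloxy)-2-methylbut-1-enyl]-4-methyl-5,6-dihydro-2H-pyran-2-one | CC1=CC(=O)O[C@@H](C1)/C=C(/C)[C@@H](O[Si](C)(C)C(C)(C)C)CO[Si](C)(C)C(C)(C)C | intermediate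
15 | (2Z,5S,6Z,8R)-8,9-bis(tert-butyldimethylsilyloxy)-5-hydroxy-N-methoxy-N,3,7-trimethylnona-2,6-dienamide | CON(C)C(=O)/C=C(C)\C[C@H](O)/C=C(/C)[C@@H](O[Si](C)(C)C(C)(C)C)CO[Si](C)(C)C(C)(C)C | intermediate
16 | (2Z,5S,6Z,8R)-5,8,9-tris(tert-butyldimethylsilyloxy)-N-methoxy-N,3,7-trimethylnona-2,6-dienamide | CON(C)C(=O)/C=C(C)\C[C@H](O[Si](C)(C)C(C)(C)C)/C=C(/C)[C@@H](O[Si](C)(C)C(C)(C)C)CO[Si](C)(C)C(C)(C)C | intermediate
17 | tert-butyldimethyl(prop-2-ynyloxy)silane | C#CCO[Si](C)(C)C(C)(C)C | starting material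
18 | lithium acetylide of 17 | [Li]C#CCO[Si](C)(C)C(C)(C)C | intermediate
19 | (5Z,8S,9Z,11R)-1,8,11,12-tetrakis(tert-butyldimethylsilyloxy)-6,10-dimethyldodeca-5,9-dien-2-yn-4-one | CC(C)(C)[Si](C)(C)OCC#CC(=O)/C=C(C)\C[C@H](O[Si](C)(C)C(C)(C)C)/C=C(/C)[C@@H](O[Si](C)(C)C(C)(C)C)CO[Si](C)(C)C(C)(C)C | intermediate
20 | (4R,5Z,8S,9Z,11R)-1,8,11,12-tetrakis(tert-butyldimethylsilyloxy)-6,10-dimethyldodeca-5,9-dien-2-yn-4-ol | CC(C)(C)[Si](C)(C)OCC#C[C@H](O)/C=C(C)\C[C@H](O[Si](C)(C)C(C)(C)C)/C=C(/C)[C@@H](O[Si](C)(C)C(C)(C)C)CO[Si](C)(C)C(C)(C)C | intermediate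
21 | cyclic sodium alkoxy(alkenyl)aluminate from 20 (aluminium on C11, bonded to O6) | [Na+].COCCO[Al-]1(OCCOC)O[C@H](/C=C(C)\C[C@H](O[Si](C)(C)C(C)(C)C)/C=C(/C)[C@@H](O[Si](C)(C)C(C)(C)C)CO[Si](C)(C)C(C)(C)C)C=C1CO[Si](C)(C)C(C)(C)C | intermediate
22 | (2Z,4R,5Z,8S,9Z,11R)-1,8,11,12-tetrakis(tert-butyldimethylsilyloxy)-2-iodo-6,10-dimethyldodeca-2,5,9-trien-4-ol | CC(C)(C)[Si](C)(C)OC/C(I)=C/[C@H](O)/C=C(C)\C[C@H](O[Si](C)(C)C(C)(C)C)/C=C(/C)[C@@H](O[Si](C)(C)C(C)(C)C)CO[Si](C)(C)C(C)(C)C | intermediate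
23 | (5R)-3-(tert-butyldimethylsilyloxymethyl)-5-[(1Z,4S,5Z,7R)-4,7,8-tris(tert-butyldimethylsilyloxy)-2,6-dimethylocta-1,5-dienyl]furan-2(5H)-one | CC(C)(C)[Si](C)(C)OC[C@H](O[Si](C)(C)C(C)(C)C)/C(C)=C\[C@@H](O[Si](C)(C)C(C)(C)C)C/C(C)=C\[C@H]1OC(=O)C(CO[Si](C)(C)C(C)(C)C)=C1 | intermediate
24 | (5R)-5-[(1Z,4S,5Z,7R)-4,7-bis(tert-butyldimethylsilyloxy)-8-hydroxy-2,6-dimethylocta-1,5-dienyl]-3-(hydroxymethyl)furan-2(5H)-one | OC[C@H](O[Si](C)(C)C(C)(C)C)/C(C)=C\[C@@H](O[Si](C)(C)C(C)(C)C)C/C(C)=C\[C@H]1OC(=O)C(CO)=C1 | intermediate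
25 | (5R)-3-(bromomethyl)-5-[(1Z,4S,5Z,7R)-4,7-bis(tert-butyldimethylsilyloxy)-8-hydroxy-2,6-dimethylocta-1,5-dienyl]furan-2(5H)-one | OC[C@H](O[Si](C)(C)C(C)(C)C)/C(C)=C\[C@@H](O[Si](C)(C)C(C)(C)C)C/C(C)=C\[C@H]1OC(=O)C(CBr)=C1 | intermediate
26 | (2R,3Z,5S,7Z)-8-[(2R)-4-(bromomethyl)-5-oxo-2,5-dihydrofuran-2-yl]-2,5-bis(tert-butyldimethylsilyloxy)-3,7-dimethylocta-3,7-dienal | O=C[C@H](O[Si](C)(C)C(C)(C)C)/C(C)=C\[C@@H](O[Si](C)(C)C(C)(C)C)C/C(C)=C\[C@H]1OC(=O)C(CBr)=C1 | intermediate
27 | allylchromium dichloride from 26 (trivalent chromium on C13) | O=C[C@H](O[Si](C)(C)C(C)(C)C)/C(C)=C\[C@@H](O[Si](C)(C)C(C)(C)C)C/C(C)=C\[C@H]1OC(=O)C(C[Cr](Cl)Cl)=C1 | intermediate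
28 | (1(10)Z,4Z,2S,6R,7R,8R,9R)-2,9-bis(tert-butyldimethylsilyloxy)-8-hydroxygermacra-1(10),4,11(13)-trien-12,6-olide (6,7-trans lactone, 7,8-anti, 8,9-syn) | C=C1C(=O)O[C@@H]2/C=C(/C)C[C@H](O[Si](C)(C)C(C)(C)C)/C=C(/C)[C@@H](O[Si](C)(C)C(C)(C)C)[C@H](O)[C@@H]12 | intermediate
29 | (1(10)Z,4Z,2S,6R,7S,8R,9R)-2,9-bis(tert-butyldimethylsilyloxy)-6-hydroxygermacra-1(10),4,11(13)-trien-12,8-olide | C=C1C(=O)O[C@@H]2[C@@H]1[C@H](O)/C=C(/C)C[C@H](O[Si](C)(C)C(C)(C)C)/C=C(/C)[C@H]2O[Si](C)(C)C(C)(C)C | intermediate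
30 | (R)-2-methylbutanoic acid | CC[C@@H](C)C(=O)O | starting material
31 | (1(10)Z,4Z,2S,6R,7S,8R,9R)-2,9-bis(tert-butyldimethylsilyloxy)-6-[(R)-2-methylbutanoyloxy]germacra-1(10),4,11(13)-trien-12,8-olide | C=C1C(=O)O[C@@H]2[C@@H]1[C@H](OC(=O)[C@H](C)CC)/C=C(/C)C[C@H](O[Si](C)(C)C(C)(C)C)/C=C(/C)[C@H]2O[Si](C)(C)C(C)(C)C | intermediate
32 | (1(10)Z,4Z,2S,6R,7S,8R,9R)-2,9-dihydroxy-6-[(R)-2-methylbutanoyloxy]germacra-1(10),4,11(13)-trien-12,8-olide | C=C1C(=O)O[C@@H]2[C@@H]1[C@H](OC(=O)[C@H](C)CC)/C=C(/C)C[C@H](O)/C=C(/C)[C@H]2O | target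

**Step count and risks**

Total step count: 20. Longest linear sequence: 19 steps (steps 1–5 and 7–20, from 1); step 6 is a one-step side branch.

Steps most likely to fail:

1. Step 17. What may go wrong: intermolecular coupling competing with the slow ten-membered closure, and incomplete face selection at the aldehyde carbon, because the chair demanded by the butenolide puts the new C8–O bond syn to C9–O, against the polar Felkin–Anh preference of the α-silyloxy aldehyde.

2. Step 18. What may go wrong: the acyl shift may stop at an equilibrium that lies on the side of 28, and base may move the exocyclic double bond into the lactone ring. Fallback: it sets out from 28 and comes back at 31, so that step 19 is replaced as well, without relying on the equilibrium. O8 is blocked as the triethylsilyl ether F1 (Et3SiOTf, 2,6-lutidine). The lactone is opened with LiOH in THF/water and the carboxylate is methylated in the same flask (MeI, DMF) to the hydroxy ester F2. Its only free hydroxyl group (O6) is esterified with 30 (N,N'-dicyclohexylcarbodiimide, DMAP) to the diester F3. Brief treatment with HF·pyridine removes the triethylsilyl group selectively, and the liberated γ-hydroxy ester F4 closes onto C12 (pyridinium p-toluenesulfonate, toluene, 50 °C) to give 31.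

3. Step 7. What may go wrong: Z-to-E isomerisation of the enal through its dienolate under the fluoride/alkoxide conditions, and insufficient face selectivity at C2 with this catalyst. Fallback: it sets out from 9 and comes back at 14. A diisopinocampheylboron enolate aldol reaction of acetone ((+)-B-chlorodiisopinocampheylborane, Et3N, −78 °C, oxidative work-up; the borane enantiomer is chosen from the accepted model for methyl ketone enolates to give 2S) gives the β-hydroxy ketone F5. F5 is esterified with diethylphosphonoacetic acid (N,N'-dicyclohexylcarbodiimide, DMAP) to the phosphonoacetate F6. Intramolecular Horner–Wadsworth–Emmons olefination (LiCl, i-Pr2NEt, MeCN) then closes the same lactone 14, the ring again fixing the Z geometry.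

Further compounds
F1 | step 18 | O8 triethylsilyl ether of 28 | C=C1C(=O)O[C@@H]2/C=C(/C)C[C@H](O[Si](C)(C)C(C)(C)C)/C=C(/C)[C@@H](O[Si](C)(C)C(C)(C)C)[C@H](O[Si](CC)(CC)CC)[C@@H]12
F2 | step 18 | ring-opened methyl ester with free O6 hydroxyl and O8 triethylsilyl ether | O[C@@H]1/C=C(/C)C[C@H](O[Si](C)(C)C(C)(C)C)/C=C(/C)[C@@H](O[Si](C)(C)C(C)(C)C)[C@H](O[Si](CC)(CC)CC)[C@H]1C(=C)C(=O)OC
F3 | step 18 | O6 (R)-2-methylbutanoate of F2 | CC[C@@H](C)C(=O)O[C@@H]1/C=C(/C)C[C@H](O[Si](C)(C)C(C)(C)C)/C=C(/C)[C@@H](O[Si](C)(C)C(C)(C)C)[C@H](O[Si](CC)(CC)CC)[C@H]1C(=C)C(=O)OC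
F4 | step 18 | O8-desilylated γ-hydroxy methyl ester from F3 | CC[C@@H](C)C(=O)O[C@@H]1/C=C(/C)C[C@H](O[Si](C)(C)C(C)(C)C)/C=C(/C)[C@@H](O[Si](C)(C)C(C)(C)C)[C@H](O)[C@H]1C(=C)C(=O)OC
F5 | step 7 | (4S,5Z,7R)-7,8-bis(tert-butyldimethylsilyloxy)-4-hydroxy-6-methyloct-5-en-2-one | CC(=O)C[C@H](O)/C=C(/C)[C@@H](O[Si](C)(C)C(C)(C)C)CO[Si](C)(C)C(C)(C)C
F6 | step 7 | diethylphosphonoacetate ester of F5 | CCOP(=O)(CC(=O)O[C@@H](CC(C)=O)/C=C(/C)[C@@H](O[Si](C)(C)C(C)(C)C)CO[Si](C)(C)C(C)(C)C)OCC
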